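**Plan**

- Retrosynthesis: (i) cut the tiglate C–O bond and the acetate on O-3; (ii) re-join O-3 to the acrylate carbonyl as an α-methylene-γ-butyrolactone, possible because O-3 and the ester C=O are 1,4-related and cis across C-2/C-3 of the dihydrofuran ring (a cis-fused pair of five-membered rings); (iii) cut the aryl O-1–C-2 bond by an SN2′ transposition to a 5-aryl-3-(bromomethyl)butenolide in which C-2 is flat; (iv) cut C-2–C-3 to 5-acetylsalicylaldehyde and a 2-(methoxycarbonyl)allyl unit.
- Forward: the lactone ring arises first (allylation/lactonisation), its double bond is moved into the ring with an allylic bromide (Br2/Et3N), the dihydrofuran ring is then closed by O-1–C-2 bond formation, and the lactone is opened to the methyl ester before acetate, side-chain carbinol and tiglate are set.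
- Stereochemistry: C-3 from a ligand-controlled aldehyde allylation; C-2 from C-3, relayed by the obligatory cis ring fusion in the ring closure; the side-chain carbinol from a CBS reduction; the E olefin from tiglic acid.

Key step: step 4

Assumption: in step 2 the antipode of the C2-symmetric bis(oxazolinyl)carbazole ligand is the one that sends the allylchromium reagent to the Re face of the aldehyde (giving the 5R lactone); the hand of the ligand is the only variable that fixes C-3.

**Step 1**
Reactants: 1 5-acetyl-2-hydroxybenzaldehyde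
Product: 2 5-acetyl-2-[(tert-butyldimethylsilyl)oxy]benzaldehyde
Conditions: TBSCl, imidazole, DMF, 0 °C to rt
Reagents that add atoms: tert-butyldimethylsilyl chloride, CC(C)(C)[Si](C)(C)Cl
Why: Standard silylation of a phenol; the aryl silyl ether should tolerate the organochromium and bromination steps and is later removed by fluoride to trigger the ring closure.

**Step 2**
Reactants: 2 5-acetyl-2-[(tert-butyldimethylsilyl)oxy]benzaldehyde; 3 methyl 2-(bromomethyl)acrylate
Product: 6 (5R)-5-{5-acetyl-2-[(tert-butyldimethylsilyl)oxy]phenyl}-3-methylenedihydrofuran-2(3H)-one, via silyl ether 4 (not isolated), via hydroxy ester 5 (not isolated)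
Conditions: CrCl2 (10 mol%), chiral 1,8-bis(4-isopropyloxazolin-2-yl)carbazole ligand (12 mol%), Mn powder, TMSCl, iPr2NEt (30 mol%), THF, rt; then TsOH·H2O (cat.), wet CH2Cl2, rt
Reagents that add atoms: none
Why: Catalytic enantioselective Nozaki–Hiyama–Kishi-type 2-(alkoxycarbonyl)allylation, in which the allyl species of trivalent chromium formed from 3 adds only to the aldehyde (the aryl ketone is inert), the tridentate ligand directs it to the Re face and so sets C-3, Mn/TMSCl turn the chromium over, and acid removes the O-silyl group and closes the γ-lactone with loss of methanol.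

**Step 3**
Reactants: 6 (5R)-5-{5-acetyl-2-[(tert-butyldimethylsilyl)oxy]phenyl}-3-methylenedihydrofuran-2(3H)-one
Product: 8 (5R)-5-{5-acetyl-2-[(tert-butyldimethylsilyl)oxy]phenyl}-3-(bromomethyl)furan-2(5H)-one, via dibromide 7 (not isolated)
Conditions: Br2 (1.05 equiv), NaHCO3 (solid), CH2Cl2, 0 °C, dark; then Et3N (1.2 equiv), 0 °C
Reagents that add atoms: bromine, BrBr
Why: Bromine addition to the exocyclic methylene followed by E2 loss of HBr across C-3/C-4 of either dibromide epimer should give the conjugated butenolide with an allylic bromide (a sequence with precedent on 5-substituted α-methylene-γ-butyrolactones); the acetyl-deactivated ring and the non-enolised ketone in the acid-free medium should be left alone, and C-5 is not touched.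

**Step 4**
Reactants: 8 (5R)-5-{5-acetyl-2-[(tert-butyldimethylsilyl)oxy]phenyl}-3-(bromomethyl)furan-2(5H)-one
Product: 11 (3aS,8bS)-7-acetyl-3-methylene-3a,8b-dihydrofuro[3,2-b]benzofuran-2(3H)-one, via phenoxide 9 (not isolated), via lactone enolate 10 (not isolated)
Conditions: TBAF (1.05 equiv), THF (0.01 M), −40 to 0 °C
Reagents that add atoms: none
Why: Fluoride cleaves the aryl silyl ether, phenoxide 9 adds to lactone C-4 (the β-carbon of the butenolide, C-2 of the target) and enolate 10 expels bromide (E1cB), an intramolecular SN2′ O-alkylation of the kind well known for phenoxides with 2-(bromomethyl)acrylates and 3-(bromomethyl)butenolides. The dihydrofuran ring closes by O-1–C-2 bond formation in the 5-exo-trig mode on a trigonal carbon, and the exocyclic methylene of the acrylate is recreated in the same event. The new stereocenter at C-2 is controlled by C-3: the oxygen is carried by the aryl group on the lactone carbon next to the reacting carbon, so it can only reach the face that gives the cis-fused pair of five-membered rings, which fixes 2S from 3S. Attack at C-4 rather than at the CH2Br carbon is secured by ring size, since direct displacement would need a seven-membered ring bridged across the butenolide with a bridgehead double bond, and intermolecular SN2′ is held back by dilution. The configuration at C-3 (the acidic γ-hydrogen of the butenolide) should hold because the phenol is far more acidic, the temperature is low, and one fluoride is consumed for one weakly basic bromide set free, so no base remains once the ring is closed.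

**Step 5**
Reactants: 11 (3aS,8bS)-7-acetyl-3-methylene-3a,8b-dihydrofuro[3,2-b]benzofuran-2(3H)-one
Product: 13 methyl 2-[(2S,3S)-5-acetyl-3-hydroxy-2,3-dihydrobenzofuran-2-yl]acrylate, via potassium carboxylate 12 (not isolated)
Conditions: KOH (1.05 equiv), THF/H2O, 0 °C; evaporate; MeI, DMF, rt
Reagents that add atoms: potassium hydroxide, [K+].[OH-]; iodomethane, CI
Why: Saponification of the strained cis-fused lactone by acyl–oxygen cleavage (C-3 keeps its configuration) and SN2 O-methylation of the carboxylate salt without acidification should take out the temporary ring and turn its carbonyl into the methyl ester before the hydroxy acid can re-close.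

**Step 6**
Reactants: 13 methyl 2-[(2S,3S)-5-acetyl-3-hydroxy-2,3-dihydrobenzofuran-2-yl]acrylate
Product: 14 methyl 2-[(2S,3S)-3-acetoxy-5-acetyl-2,3-dihydrobenzofuran-2-yl]acrylate
Conditions: Ac2O, pyridine, DMAP (5 mol%), CH2Cl2, 0 °C
Reagents that add atoms: acetic anhydride, CC(=O)OC(C)=O
Why: Nucleophile-catalysed acylation of the secondary alcohol with retention at C-3, run cold and on crude 13 so that acetylation outruns re-lactonisation and the base-sensitive β-aryloxy acrylate is not attacked.

**Step 7**
Reactants: 14 methyl 2-[(2S,3S)-3-acetoxy-5-acetyl-2,3-dihydrobenzofuran-2-yl]acrylate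
Product: 15 methyl 2-{(2S,3S)-3-acetoxy-5-[(1S)-1-hydroxyethyl]-2,3-dihydrobenzofuran-2-yl}acrylate
Conditions: (R)-Me-CBS (20 mol%), BH3·SMe2 (0.7 equiv), THF, −20 °C; MeOH quench
Reagents that add atoms: none
Why: CBS reduction of an aryl methyl ketone, in which the (R)-oxazaborolidine delivers hydride to the Re face to give the S carbinol under reagent control, while the esters and the electron-poor 1,1-disubstituted alkene should not react with borane at this temperature.

**Step 8**
Reactants: 15 methyl 2-{(2S,3S)-3-acetoxy-5-[(1S)-1-hydroxyethyl]-2,3-dihydrobenzofuran-2-yl}acrylate; 16 tiglic acid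
Product: 17 (1S)-1-{(2S,3S)-3-acetoxy-2-[1-(methoxycarbonyl)vinyl]-2,3-dihydrobenzofuran-5-yl}ethyl (E)-2-methylbut-2-enoate
Conditions: DCC, DMAP (10 mol%), CH2Cl2, 0 °C to rt
Reagents that add atoms: none
Why: Steglich esterification acylates the carbinol oxygen, so the benzylic centre is retained, and the thermodynamically preferred E geometry of the tigloyl group is not at risk under these neutral conditions.

**Compound list**

1 | 5-acetyl-2-hydroxybenzaldehyde | CC(=O)c1ccc(O)c(C=O)c1 | starting material
2 | 5-acetyl-2-[(tert-butyldimethylsilyl)oxy]benzaldehyde | CC(=O)c1ccc(O[Si](C)(C)C(C)(C)C)c(C=O)c1 | intermediate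
3 | methyl 2-(bromomethyl)acrylate | C=C(CBr)C(=O)OC | starting material
4 | methyl (4R)-4-{5-acetyl-2-[(tert-butyldimethylsilyl)oxy]phenyl}-2-methylene-4-[(trimethylsilyl)oxy]butanoate | C=C(C[C@@H](O[Si](C)(C)C)c1cc(C(C)=O)ccc1O[Si](C)(C)C(C)(C)C)C(=O)OC | intermediate
5 | methyl (4R)-4-{5-acetyl-2-[(tert-butyldimethylsilyl)oxy]phenyl}-4-hydroxy-2-methylenebutanoate | C=C(C[C@@H](O)c1cc(C(C)=O)ccc1O[Si](C)(C)C(C)(C)C)C(=O)OC | intermediate
6 | (5R)-5-{5-acetyl-2-[(tert-butyldimethylsilyl)oxy]phenyl}-3-methylenedihydrofuran-2(3H)-one | C=C1C[C@H](c2cc(C(C)=O)ccc2O[Si](C)(C)C(C)(C)C)OC1=O | intermediate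
7 | (5R)-5-{5-acetyl-2-[(tert-butyldimethylsilyl)oxy]phenyl}-3-bromo-3-(bromomethyl)dihydrofuran-2(3H)-one, both C-3 epimers | BrCC1(Br)C[C@H](c2cc(C(C)=O)ccc2O[Si](C)(C)C(C)(C)C)OC1=O | intermediate
8 | (5R)-5-{5-acetyl-2-[(tert-butyldimethylsilyl)oxy]phenyl}-3-(bromomethyl)furan-2(5H)-one | BrCC1=C[C@H](c2cc(C(C)=O)ccc2O[Si](C)(C)C(C)(C)C)OC1=O | intermediate
9 | tetrabutylammonium 4-acetyl-2-[(2R)-4-(bromomethyl)-5-oxo-2,5-dihydrofuran-2-yl]phenoxide | CCCC[N+](CCCC)(CCCC)CCCC.[O-]c1ccc(C(C)=O)cc1[C@@H]1OC(=O)C(CBr)=C1 | intermediate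
10 | tetrabutylammonium (3aS,8bS)-7-acetyl-3-(bromomethyl)-3a,8b-dihydrofuro[3,2-b]benzofuran-2-olate | CCCC[N+](CCCC)(CCCC)CCCC.[O-]C1=C(CBr)[C@@H]2Oc3ccc(C(C)=O)cc3[C@@H]2O1 | intermediate
11 | (3aS,8bS)-7-acetyl-3-methylene-3a,8b-dihydrofuro[3,2-b]benzofuran-2(3H)-one (cis-fused tricyclic α-methylene lactone) | C=C1[C@@H]2Oc3ccc(C(C)=O)cc3[C@@H]2OC1=O | intermediate
12 | potassium 2-[(2S,3S)-5-acetyl-3-hydroxy-2,3-dihydrobenzofuran-2-yl]acrylate | [K+].[O-]C(=O)C(=C)[C@@H]1Oc2ccc(C(C)=O)cc2[C@@H]1O | intermediate
13 | methyl 2-[(2S,3S)-5-acetyl-3-hydroxy-2,3-dihydrobenzofuran-2-yl]acrylate | C=C(C(=O)OC)[C@@H]1Oc2ccc(C(C)=O)cc2[C@@H]1O | intermediate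
14 | methyl 2-[(2S,3S)-3-acetoxy-5-acetyl-2,3-dihydrobenzofuran-2-yl]acrylate | C=C(C(=O)OC)[C@@H]1Oc2ccc(C(C)=O)cc2[C@@H]1OC(C)=O | intermediate
15 | methyl 2-{(2S,3S)-3-acetoxy-5-[(1S)-1-hydroxyethyl]-2,3-dihydrobenzofuran-2-yl}acrylate | C=C(C(=O)OC)[C@@H]1Oc2ccc([C@H](C)O)cc2[C@@H]1OC(C)=O | intermediate
16 | tiglic acid, (E)-2-methylbut-2-enoic acid | C/C=C(\C)C(=O)O | starting material
17 | (1S)-1-{(2S,3S)-3-acetoxy-2-[1-(methoxycarbonyl)vinyl]-2,3-dihydrobenzofuran-5-yl}ethyl (E)-2-methylbut-2-enoate | C=C(C(=O)OC)[C@@H]1Oc2ccc([C@H](C)OC(=O)/C(C)=C/C)cc2[C@@H]1OC(C)=O | target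

**Count and risks**

Total step count: 8. Longest linear sequence: 8 steps (1 to 17); 3 and 16 are bought.

Steps most likely to fail:

1. Step 4. What may go wrong: deprotonation at the γ-position of the butenolide by phenoxide or fluoride (erosion of configuration at C-3 through the achiral 2-oxidofuran) and intermolecular SN2′ oligomerisation may compete with ring closure. The fallback sets out from 8 and comes back at 11; it replaces the anionic closure by a Tsuji–Trost allylic etherification under neutral conditions. Bromide in 8 is exchanged for acetate (KOAc, DMF, 0 °C) to give [(5R)-5-{5-acetyl-2-[(tert-butyldimethylsilyl)oxy]phenyl}-2-oxo-2,5-dihydrofuran-3-yl]methyl acetate F3. HF·pyridine in THF then removes the silyl group without base to give [(5R)-5-(5-acetyl-2-hydroxyphenyl)-2-oxo-2,5-dihydrofuran-3-yl]methyl acetate F4. Pd(PPh3)4 (5 mol%, zerovalent palladium) in THF ionises the allylic acetate to a π-allyl complex of divalent palladium on the face away from the aryl group, and the phenol attacks lactone C-4 anti to the metal; the ring fusion again allows only the cis product, 11.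

2. Step 3. What may go wrong: bromination at the wrong site (enol bromination of the aryl methyl ketone, ring bromination ortho to the silyloxy group) may outrun addition to the electron-poor exocyclic alkene, or HBr may be lost toward the exocyclic carbon. The fallback sets out from 2 and comes back at 8; it builds the bromomethyl butenolide by ring-closing metathesis with no electrophilic halogen. Enantioselective addition of divinylzinc to 2, catalysed by the 3-exo-morpholinoisoborneol antipode that adds to the Re face (toluene, 0 °C), should give (1R)-1-{5-acetyl-2-[(tert-butyldimethylsilyl)oxy]phenyl}prop-2-en-1-ol F1. Esterification with 2-(bromomethyl)acrylic acid (DCC, CH2Cl2, 0 °C) gives (1R)-1-{5-acetyl-2-[(tert-butyldimethylsilyl)oxy]phenyl}prop-2-en-1-yl 2-(bromomethyl)acrylate F2. Ring-closing metathesis with the second-generation Hoveyda–Grubbs catalyst (toluene, 80 °C) closes the butenolide and gives 8.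

3. Step 5. What may go wrong: re-closure of the ring-opened acid or ester to the lactone during O-methylation and isolation, so that the free hydroxy ester cannot be carried forward clean. The fallback sets out from 11 and comes back at 14; it traps the hydroxyl before anything can re-close. The potassium salt 12, formed as in step 5, is silylated on both oxygens (TBSCl, imidazole, DMF) to give tert-butyldimethylsilyl 2-{(2S,3S)-5-acetyl-3-[(tert-butyldimethylsilyl)oxy]-2,3-dihydrobenzofuran-2-yl}acrylate F5. Aqueous acetic acid in THF hydrolyses only the silyl ester to 2-{(2S,3S)-5-acetyl-3-[(tert-butyldimethylsilyl)oxy]-2,3-dihydrobenzofuran-2-yl}acrylic acid F6, which cannot lactonise. MeI/KHCO3 in DMF gives methyl 2-{(2S,3S)-5-acetyl-3-[(tert-butyldimethylsilyl)oxy]-2,3-dihydrobenzofuran-2-yl}acrylate F7. HF·pyridine followed in the same flask by Ac2O/pyridine then gives 14, with 13 formed in between and not isolated.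

**Further compounds**

F1 | step 3 | (1R)-1-{5-acetyl-2-[(tert-butyldimethylsilyl)oxy]phenyl}prop-2-en-1-ol | C=C[C@@H](O)c1cc(C(C)=O)ccc1O[Si](C)(C)C(C)(C)C
F2 | step 3 | (1R)-1-{5-acetyl-2-[(tert-butyldimethylsilyl)oxy]phenyl}prop-2-en-1-yl 2-(bromomethyl)acrylate | C=C[C@@H](OC(=O)C(=C)CBr)c1cc(C(C)=O)ccc1O[Si](C)(C)C(C)(C)C
F3 | step 4 | [(5R)-5-{5-acetyl-2-[(tert-butyldimethylsilyl)oxy]phenyl}-2-oxo-2,5-dihydrofuran-3-yl]methyl acetate | CC(=O)OCC1=C[C@H](c2cc(C(C)=O)ccc2O[Si](C)(C)C(C)(C)C)OC1=O
F4 | step 4 | [(5R)-5-(5-acetyl-2-hydroxyphenyl)-2-oxo-2,5-dihydrofuran-3-yl]methyl acetate | CC(=O)OCC1=C[C@H](c2cc(C(C)=O)ccc2O)OC1=O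
F5 | step 5 | tert-butyldimethylsilyl 2-{(2S,3S)-5-acetyl-3-[(tert-butyldimethylsilyl)oxy]-2,3-dihydrobenzofuran-2-yl}acrylate | C=C(C(=O)O[Si](C)(C)C(C)(C)C)[C@@H]1Oc2ccc(C(C)=O)cc2[C@@H]1O[Si](C)(C)C(C)(C)C
F6 | step 5 | 2-{(2S,3S)-5-acetyl-3-[(tert-butyldimethylsilyl)oxy]-2,3-dihydrobenzofuran-2-yl}acrylic acid | C=C(C(=O)O)[C@@H]1Oc2ccc(C(C)=O)cc2[C@@H]1O[Si](C)(C)C(C)(C)C
F7 | step 5 | methyl 2-{(2S,3S)-5-acetyl-3-[(tert-butyldimethylsilyl)oxy]-2,3-dihydrobenzofuran-2-yl}acrylate | C=C(C(=O)OC)[C@@H]1Oc2ccc(C(C)=O)cc2[C@@H]1O[Si](C)(C)C(C)(C)C
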